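The cyclohexane ring of the quinic acid core is cut at C1–C6 and C2–C3. C1 is a quaternary ring carbon carrying both OH and CO2H and lying between the C2 and C6 methylenes, which is the pattern an α-oxyacrylate leaves after a Diels–Alder reaction with butadiene. One cycloaddition of butadiene to methylene dioxolanone 5, a lactate-derived α-oxyacrylate whose O and CO2 are tied into a tert-butyl acetal, closes the carbocycle and fixes C1. The C4–C5 alkene then lets C1 dictate C5 (iodolactonisation) and C3/C4 (elimination, dihydroxylation on the open face), giving (−)-quinide, which is esterified at O3, then O4, and unmasked with acid.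

Key step: step 4

Remark (assumption): the target is read as 3-O-(E)-caffeoyl-4-O-(E)-p-coumaroyl-(−)-quinic acid, with O1, O3 and O4 on one ring face and CO2H and O5 on the other. Quinic acid numbering is used for the core throughout. The (R)-acetal from (R)-lactic acid is the series that leads to this enantiomer. The two acetoxycinnamic acids are prepared rather than assumed to be stocked.

Step 1
Reactants: 1 (R)-lactic acid; 2 pivalaldehyde
Product: 3 (2R,5R)-2-tert-butyl-5-methyl-1,3-dioxolan-4-one
Conditions: p-TsOH (cat.), H2SO4 (cat.), pentane, reflux, Dean–Stark; recrystallise from Et2O/pentane, −78 °C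
Reagents that add atoms: none
Why: Acid-catalysed acetalisation of the α-hydroxy acid (Seebach dioxolanone formation) with azeotropic water removal should favour the cis isomer under equilibrating conditions, and cold recrystallisation should remove the trans isomer, which would otherwise carry the opposite acetal configuration into the dienophile.

Step 2
Reactants: 3 (2R,5R)-2-tert-butyl-5-methyl-1,3-dioxolan-4-one
Product: 4 (2S,5S)-5-bromo-2-tert-butyl-5-methyl-1,3-dioxolan-4-one
Conditions: NBS, AIBN (cat.), PhCF3, 80 °C
Reagents that add atoms: N-bromosuccinimide, O=C1CCC(=O)N1Br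
Why: Wohl–Ziegler-type radical bromination should occur at C5, where hydrogen abstraction gives a captodative radical flanked by ring oxygen and carbonyl, with bromine expected to enter anti to tert-butyl, although the C5 configuration is irrelevant because the next step erases it.

Step 3
Reactants: 4 (2S,5S)-5-bromo-2-tert-butyl-5-methyl-1,3-dioxolan-4-one
Product: 5 (R)-2-tert-butyl-5-methylene-1,3-dioxolan-4-one
Conditions: Et3N, Et2O, 0 °C → rt; distil, store cold over BHT
Reagents that add atoms: none
Why: E2 dehydrobromination can only use the methyl hydrogens, so the exocyclic alkene must form, and the acetal carbon, now the sole stereocentre, is not touched.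

Step 4
Reactants: 5 (R)-2-tert-butyl-5-methylene-1,3-dioxolan-4-one; 6 buta-1,3-diene
Product: 7 (2R,5S)-2-tert-butyl-1,3-dioxaspiro[4.5]dec-7-en-4-one
Conditions: 6 (excess), toluene, BHT (cat.), sealed vessel, 100 °C
Reagents that add atoms: none
Why: s-cis Butadiene and the exocyclic C=C of 5 combine in a concerted, suprafacial thermal [4+2] cycloaddition of normal electron demand, the diene termini bonding to the acetal-ring carbon (future C1, giving C1–C6) and to the methylene carbon (future C2, giving C2–C3). The closest known reaction type is the Diels–Alder reaction of α-acyloxyacrylates, and specifically of 2-tert-butyl-5-methylene-1,3-dioxolan-4-ones, with simple dienes. The cyclohexene ring is closed by the intermolecular cycloaddition itself, both σ-bonds forming in one event, not by a separate cyclisation. The only new stereocentre, the spiro carbon, is controlled by the acetal carbon: the tert-butyl group shields one face of the nearly flat dioxolanone, so the diene bonds anti to it and the former methylene carbon ends up cis to tert-butyl, which corresponds to the (S)-hydroxy acid. Only π-facial selectivity is needed, since symmetric butadiene raises no regio- or endo/exo question, and it is secured by the tert-butyl group two atoms from the reacting carbon. BHT and moderate temperature should hold back radical polymerisation of both partners.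

Step 5
Reactants: 7 (2R,5S)-2-tert-butyl-1,3-dioxaspiro[4.5]dec-7-en-4-one
Product: 9 (1S,4R,5R)-1-hydroxy-4-iodo-6-oxabicyclo[3.2.1]octan-7-one, via hydroxy acid 8 (not isolated)
Conditions: LiOH (1.1 equiv), THF/H2O, 0 °C → rt; Et2O wash; then NaHCO3, I2, KI, H2O, 0 °C → rt, dark
Reagents that add atoms: lithium hydroxide, [Li+].[OH-]; iodine, II
Why: Saponification opens the dioxolanone and the hemiacetal sheds pivalaldehyde, after which kinetic 5-exo iodolactonisation lets the C1 carboxylate reach only C5 on its own ring face while iodine adds anti at C4, so C5 is set by C1.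

Step 6
Reactants: 9 (1S,4R,5R)-1-hydroxy-4-iodo-6-oxabicyclo[3.2.1]octan-7-one
Product: 10 (1S,5R)-1-hydroxy-6-oxabicyclo[3.2.1]oct-3-en-7-one
Conditions: DBU, toluene, 90 °C
Reagents that add atoms: none
Why: E2 dehydroiodination must go towards C3, which has a hydrogen anti-periplanar to the iodine, because the C5 hydrogen is syn to iodine and the C1 hydroxyl sits on the same face as iodine and cannot displace it.

Step 7
Reactants: 10 (1S,5R)-1-hydroxy-6-oxabicyclo[3.2.1]oct-3-en-7-one
Product: 11 (−)-quinide, (1S,3R,4R,5R)-1,3,4-trihydroxy-6-oxabicyclo[3.2.1]octan-7-one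
Conditions: OsO4 (cat.), NMO, acetone/H2O (9:1), rt; Na2SO3 quench
Reagents that add atoms: osmium tetroxide, O=[Os](=O)(=O)=O; N-methylmorpholine N-oxide, C[N+]1([O-])CCOCC1; water, O
Why: Upjohn syn-dihydroxylation should take place on the alkene face away from the two-atom lactone bridge, which places the C3 and C4 hydroxyls cis to each other and trans to the C5–O bond, as in quinic acid.

Step 8
Reactants: 12 caffeic acid
Product: 13 (E)-3,4-diacetoxycinnamic acid
Conditions: Ac2O, pyridine, DMAP (cat.), rt; aq. HCl work-up
Reagents that add atoms: acetic anhydride, CC(=O)OC(C)=O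
Why: Standard O-acetylation of both phenols, with any mixed anhydride at the carboxyl hydrolysed back to the acid during the aqueous work-up.

Step 9
Reactants: 11 (−)-quinide; 13 (E)-3,4-diacetoxycinnamic acid
Product: 15 3-O-[(E)-3,4-diacetoxycinnamoyl]-1,5-quinide, via acid chloride 14 (not isolated)
Conditions: 13, (COCl)2, DMF (cat.), CH2Cl2, rt, evaporate; then 11, pyridine/CH2Cl2, slow addition of 14 (1.0 equiv), −20 → 0 °C
Reagents that add atoms: none
Why: Acyl chloride esterification should select O3–H, the only equatorial secondary hydroxyl of the locked bicycle, over the axial O4–H and the tertiary bridgehead O1–H, the same preference that governs the known selective O3 silylation of quinide.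

Step 10
Reactants: 16 p-coumaric acid
Product: 17 (E)-4-acetoxycinnamic acid
Conditions: Ac2O, pyridine, DMAP (cat.), rt; aq. HCl work-up
Reagents that add atoms: acetic anhydride, CC(=O)OC(C)=O
Why: Standard O-acetylation of the phenol, the carboxyl mixed anhydride being hydrolysed on work-up.

Step 11
Reactants: 15 3-O-[(E)-3,4-diacetoxycinnamoyl]-1,5-quinide; 17 (E)-4-acetoxycinnamic acid
Product: 19 3-O-[(E)-3,4-diacetoxycinnamoyl]-4-O-[(E)-4-acetoxycinnamoyl]-1,5-quinide, via acid chloride 18 (not isolated)
Conditions: 17, (COCl)2, DMF (cat.), CH2Cl2, rt, evaporate; then 15, 18 (1.3 equiv), pyridine, DMAP (cat.), CH2Cl2, 0 °C → rt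
Reagents that add atoms: none
Why: DMAP-catalysed acylation should esterify the remaining secondary (axial) O4–H while the tertiary O1–H stays free, and a shift of the O3 ester to O4 is not expected because it would move the acyl group from an equatorial to an axial oxygen.

Step 12
Reactants: 19 3-O-[(E)-3,4-diacetoxycinnamoyl]-4-O-[(E)-4-acetoxycinnamoyl]-1,5-quinide
Product: 20 3-O-(E)-caffeoyl-4-O-(E)-p-coumaroyl-(−)-quinic acid, (1R,3R,4S,5R)
Conditions: 1 M aq. HCl/THF (1:3), rt, argon, dark
Reagents that add atoms: water, O
Why: Acid-catalysed acyl–oxygen hydrolysis should remove the three aryl acetates and open the strained bicyclic lactone with retention at C5, while the conjugated, hindered cinnamoyl esters of the secondary alcohols react much more slowly and the acidic medium disfavours base-type acyl shifts.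

Compound list
1 | (R)-lactic acid | C[C@@H](O)C(=O)O | starting material
2 | pivalaldehyde | CC(C)(C)C=O | starting material
3 | (2R,5R)-2-tert-butyl-5-methyl-1,3-dioxolan-4-one, tert-butyl and methyl cis | C[C@H]1O[C@@H](C(C)(C)C)OC1=O | intermediate
4 | (2S,5S)-5-bromo-2-tert-butyl-5-methyl-1,3-dioxolan-4-one, bromine drawn trans to tert-butyl (either C5 epimer serves) | C[C@@]1(Br)O[C@@H](C(C)(C)C)OC1=O | intermediate
5 | (R)-2-tert-butyl-5-methylene-1,3-dioxolan-4-one | C=C1O[C@@H](C(C)(C)C)OC1=O | intermediate
6 | buta-1,3-diene | C=CC=C | starting material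
7 | (2R,5S)-2-tert-butyl-1,3-dioxaspiro[4.5]dec-7-en-4-one, allylic ring CH2 trans to tert-butyl | C1=CC[C@@]2(O[C@@H](C(C)(C)C)OC2=O)CC1 | intermediate
8 | (S)-1-hydroxycyclohex-3-ene-1-carboxylic acid, present as its lithium carboxylate | O[C@]1(C(=O)O)CC=CCC1 | intermediate
9 | (1S,4R,5R)-1-hydroxy-4-iodo-6-oxabicyclo[3.2.1]octan-7-one, iodine trans to the lactone oxygen | O[C@@]12CC[C@@H](I)[C@@H](C1)OC2=O | intermediate
10 | (1S,5R)-1-hydroxy-6-oxabicyclo[3.2.1]oct-3-en-7-one | O[C@@]12CC=C[C@@H](C1)OC2=O | intermediate
11 | (−)-quinide, (1S,3R,4R,5R)-1,3,4-trihydroxy-6-oxabicyclo[3.2.1]octan-7-one (quinic acid 1,5-lactone) | O[C@@]12C[C@@H](O)[C@@H](O)[C@@H](C1)OC2=O | intermediate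
12 | caffeic acid, (E) | OC(=O)/C=C/c1ccc(O)c(O)c1 | starting material
13 | (E)-3,4-diacetoxycinnamic acid | CC(=O)Oc1ccc(/C=C/C(=O)O)cc1OC(C)=O | intermediate
14 | (E)-3,4-diacetoxycinnamoyl chloride | CC(=O)Oc1ccc(/C=C/C(=O)Cl)cc1OC(C)=O | intermediate
15 | 3-O-[(E)-3,4-diacetoxycinnamoyl]-1,5-quinide, O1–H and O4–H free | O[C@@]12C[C@@H](OC(=O)/C=C/c3ccc(OC(C)=O)c(OC(C)=O)c3)[C@@H](O)[C@@H](C1)OC2=O | intermediate
16 | p-coumaric acid, (E) | OC(=O)/C=C/c1ccc(O)cc1 | starting material
17 | (E)-4-acetoxycinnamic acid | CC(=O)Oc1ccc(/C=C/C(=O)O)cc1 | intermediate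
18 | (E)-4-acetoxycinnamoyl chloride | CC(=O)Oc1ccc(/C=C/C(=O)Cl)cc1 | intermediate
19 | 3-O-[(E)-3,4-diacetoxycinnamoyl]-4-O-[(E)-4-acetoxycinnamoyl]-1,5-quinide, O1–H free | O[C@@]12C[C@@H](OC(=O)/C=C/c3ccc(OC(C)=O)c(OC(C)=O)c3)[C@@H](OC(=O)/C=C/c3ccc(OC(C)=O)cc3)[C@@H](C1)OC2=O | intermediate
20 | 3-O-(E)-caffeoyl-4-O-(E)-p-coumaroyl-(−)-quinic acid, (1R,3R,4S,5R)-3-caffeoyloxy-4-p-coumaroyloxy-1,5-dihydroxycyclohexane-1-carboxylic acid | O=C(/C=C/c1ccc(O)cc1)O[C@H]1[C@H](O)C[C@](O)(C(=O)O)C[C@H]1OC(=O)/C=C/c1ccc(O)c(O)c1 | target

Total step count: 12.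
Longest linear sequence: 10 steps (steps 1–7, 9, 11 and 12, from (R)-lactic acid); steps 8 and 10 are one-step side branches.

Steps most likely to fail

Step 9. The mono-acylation may not discriminate cleanly between the equatorial O3 and axial O4 hydroxyls, or may run on to the diester. The fallback sets out from 11 and comes back at 19, installing the O4 ester first under protecting-group control. Quinide 11 is silylated at O3 with TBSCl and imidazole in DMF at 0 °C to give 3-O-TBS-1,5-quinide F1. The remaining secondary hydroxyl is acylated with acid chloride 18 (pyridine, DMAP) to give 3-O-TBS-4-O-[(E)-4-acetoxycinnamoyl]-1,5-quinide F2. The silyl group is removed with HF·pyridine in THF, an acidic fluoride source chosen to avoid acyl shift and aryl acetate loss, giving 4-O-[(E)-4-acetoxycinnamoyl]-1,5-quinide F3. The freed equatorial O3–H is then esterified with acid chloride 14 in pyridine at low temperature to give 19.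

Step 12. The hydrolysis of three aryl acetates may be slow enough that the long acid exposure starts to cleave a cinnamoyl ester or lets the O4 ester shift to the newly freed O5. The fallback sets out from 19 and comes back at 20, dividing the two tasks between two mechanisms. A short treatment with aqueous HCl in THF is run only until the lactone has opened, giving 3-O-[(E)-3,4-diacetoxycinnamoyl]-4-O-[(E)-4-acetoxycinnamoyl]quinic acid F4; partly deacetylated material is carried along, since it converges. The phenolic acetates are then removed by chemoselective hydrazinolysis with hydrazine acetate in DMF at room temperature. Aryl esters react far faster than the alkyl cinnamates and the free carboxylic acid is inert, so this should give 20.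

Step 4. Radical polymerisation of the acetal dienophile or of butadiene may outrun the cycloaddition, or facial control may erode at the temperature needed. The fallback sets out from 6 and comes back at 8, replacing auxiliary control by resolution. Butadiene 6 is heated with achiral methyl 2-acetoxyacrylate F5 (toluene, hydroquinone, sealed vessel, about 140 °C) to give racemic methyl 1-acetoxycyclohex-3-ene-1-carboxylate F6. NaOH in aqueous methanol cleaves both esters to racemic 1-hydroxycyclohex-3-ene-1-carboxylic acid F7. Fractional crystallisation of its 1-phenylethylammonium salt F8 follows; the single amine enantiomer that crystallises with the (S)-acid is to be settled by trial. Acidification should then deliver the (S)-acid 8, which enters the iodolactonisation half of step 5.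

Further compounds
F1 | step 9 | 3-O-(tert-butyldimethylsilyl)-1,5-quinide | O[C@@]12C[C@@H](O[Si](C)(C)C(C)(C)C)[C@@H](O)[C@@H](C1)OC2=O
F2 | step 9 | 3-O-(tert-butyldimethylsilyl)-4-O-[(E)-4-acetoxycinnamoyl]-1,5-quinide | O[C@@]12C[C@@H](O[Si](C)(C)C(C)(C)C)[C@@H](OC(=O)/C=C/c3ccc(OC(C)=O)cc3)[C@@H](C1)OC2=O
F3 | step 9 | 4-O-[(E)-4-acetoxycinnamoyl]-1,5-quinide | O[C@@]12C[C@@H](O)[C@@H](OC(=O)/C=C/c3ccc(OC(C)=O)cc3)[C@@H](C1)OC2=O
F4 | step 12 | 3-O-[(E)-3,4-diacetoxycinnamoyl]-4-O-[(E)-4-acetoxycinnamoyl]quinic acid | CC(=O)Oc1ccc(/C=C/C(=O)O[C@H]2[C@H](O)C[C@](O)(C(=O)O)C[C@H]2OC(=O)/C=C/c2ccc(OC(C)=O)c(OC(C)=O)c2)cc1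
F5 | step 4 | methyl 2-acetoxyacrylate | C=C(OC(C)=O)C(=O)OC
F6 | step 4 | racemic methyl 1-acetoxycyclohex-3-ene-1-carboxylate | COC(=O)C1(OC(C)=O)CC=CCC1
F7 | step 4 | racemic 1-hydroxycyclohex-3-ene-1-carboxylic acid | OC1(C(=O)O)CC=CCC1
F8 | step 4 | 1-phenylethylammonium (S)-1-hydroxycyclohex-3-ene-1-carboxylate, amine stereochemistry not shown | CC([NH3+])c1ccccc1.O[C@]1(C(=O)[O-])CC=CCC1
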